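**Retrosynthetic overview**
1. Target 10 is cut at the CH2 bridge into aryl ketone 4 (ring A), acetylfilicinic acid 7 (ring B) and formaldehyde; this union is the last step and forms no ring.
2. Ring A: the two phenolic C–O bonds of 4 are cut back to C–H bonds of 4'-methoxypropiophenone 1 (twofold ketone-directed C–H hydroxylation, the key step). The methyl ether is bought in place, para to the ketone, so no selective O-methylation is needed.
3. Ring B: 7 is cut back to 2,4,6-trihydroxyacetophenone 5 by removing the two C-methyl groups (dearomatising gem-dimethylation).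
4. Ring order: both six-membered rings are bought as benzene rings; ring A is oxygenated in step 1, ring B is dearomatised in step 2, and the two are joined in step 3.

Assumption: the target SMILES has no stereocentre (the quaternary carbon carries two methyl groups), so the compound is achiral and no stereocontrol is needed; the keto–enol tautomer of the SMILES is drawn throughout.

**Route**

Step 1
Reactants: 1 4'-methoxypropiophenone
Product: 4 2,6-dihydroxy-4-methoxypropiophenone, via 5-methoxy-2-propanoylphenyl trifluoroacetate 2 (not isolated), via 5-methoxy-2-propanoyl-1,3-phenylene bis(trifluoroacetate) 3 (not isolated)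
Conditions: Pd(OAc)2 (10 mol%), K2S2O8 (5 equiv, two portions), TFA/TFAA 9:1, 60 °C, 24 h; then THF/H2O, rt
Reagents that add atoms: trifluoroacetic acid, OC(=O)C(F)(F)F
Why: Proposed new method: one-pot twofold ketone-directed ortho C–H hydroxylation – the propanoyl oxygen directs cyclopalladation by electrophilic divalent palladium (Pd(O2CCF3)2 formed in TFA) at C2, K2S2O8 oxidises the palladacycle to tetravalent palladium and C–O reductive elimination releases aryl trifluoroacetate 2, whose new oxygen comes from trifluoroacetate; because that oxygen is masked as a non-chelating, oxidation-resistant ester and the ketone oxygen then points toward the remaining ortho C–H, a second identical cycle gives 3, and water cleaves both esters to 4; the closest known reaction is the palladium- or ruthenium-catalysed single ortho-hydroxylation of aryl ketones in TFA/TFAA, which has not been driven to the 2,6-diol; no stereocentre is formed.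

Step 2
Reactants: 5 2,4,6-trihydroxyacetophenone
Product: 7 acetylfilicinic acid (2-acetyl-3,5-dihydroxy-4,4-dimethylcyclohexa-2,5-dien-1-one), via 2,4,6-trihydroxy-3-methylacetophenone 6 (not isolated)
Conditions: NaOMe (3.2 equiv), MeI (2.2 equiv), MeOH, 0 °C to rt, 16 h; then 1 M HCl
Reagents that add atoms: iodomethane, CI
Why: Dearomatising C-alkylation of the phloroglucinol polyanion, a known way to acylfilicinic acids: the first methyl enters at C3 to give 6, a second C-methylation at the same carbon breaks aromaticity and gives the strongly acidic β-triketone 7, whose stabilised enolate reacts no further at this stoichiometry and which is separated from the phenolic by-products by its higher acidity; the new quaternary carbon carries two identical methyl groups, so no stereocentre arises.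

Step 3
Reactants: 4 2,6-dihydroxy-4-methoxypropiophenone (2.0 equiv, excess recovered); 7 acetylfilicinic acid (1.0 equiv)
Product: 10 2-acetyl-6-[(2,4-dihydroxy-6-methoxy-3-propanoylphenyl)methyl]-3,5-dihydroxy-4,4-dimethylcyclohexa-2,5-dien-1-one (target), via 6-(hydroxymethyl)acetylfilicinic acid 8 (not isolated), via 6-methylidene trione 9 (not isolated)
Conditions: 1% aq. KOH, 37% aq. CH2O (1.0 equiv, dropwise), 0 °C to rt, 10 min; then 1 M HCl to pH 2
Reagents that add atoms: formaldehyde, C=O
Why: Knoevenagel condensation of 7 with formaldehyde gives 8 and, by loss of water, the methylene trione 9, which is trapped by Michael (Friedel–Crafts-type) addition of the phenoxide of 4 at C3 (C3 and C5 are equivalent, and 7 has only one free ring carbon); excess 4 and the reversible partner exchange of such methylene-bis compounds in alkali favour the mixed dimer; no stereocentre is formed.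

**Compound list**
1 | 1-(4-methoxyphenyl)propan-1-one (4'-methoxypropiophenone), achiral | CCC(=O)c1ccc(OC)cc1 | starting material
2 | 5-methoxy-2-propanoylphenyl trifluoroacetate, achiral | CCC(=O)c1ccc(OC)cc1OC(=O)C(F)(F)F | intermediate
3 | 5-methoxy-2-propanoyl-1,3-phenylene bis(trifluoroacetate), achiral | CCC(=O)c1c(OC(=O)C(F)(F)F)cc(OC)cc1OC(=O)C(F)(F)F | intermediate
4 | 1-(2,6-dihydroxy-4-methoxyphenyl)propan-1-one (2,6-dihydroxy-4-methoxypropiophenone), achiral | CCC(=O)c1c(O)cc(OC)cc1O | intermediate
5 | 1-(2,4,6-trihydroxyphenyl)ethan-1-one (2,4,6-trihydroxyacetophenone), achiral | CC(=O)c1c(O)cc(O)cc1O | starting material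
6 | 1-(2,4,6-trihydroxy-3-methylphenyl)ethan-1-one, achiral | CC(=O)c1c(O)cc(O)c(C)c1O | intermediate
7 | 2-acetyl-3,5-dihydroxy-4,4-dimethylcyclohexa-2,5-dien-1-one (acetylfilicinic acid), achiral | CC(=O)C1=C(O)C(C)(C)C(O)=CC1=O | intermediate
8 | 2-acetyl-3,5-dihydroxy-6-(hydroxymethyl)-4,4-dimethylcyclohexa-2,5-dien-1-one, achiral | CC(=O)C1=C(O)C(C)(C)C(O)=C(CO)C1=O | intermediate
9 | 2-acetyl-3-hydroxy-4,4-dimethyl-6-methylidenecyclohex-2-ene-1,5-dione, achiral | CC(=O)C1=C(O)C(C)(C)C(=O)C(=C)C1=O | intermediate
10 | 2-acetyl-6-[(2,4-dihydroxy-6-methoxy-3-propanoylphenyl)methyl]-3,5-dihydroxy-4,4-dimethylcyclohexa-2,5-dien-1-one, achiral | CCC(=O)c1c(O)cc(OC)c(CC2=C(O)C(C)(C)C(O)=C(C(C)=O)C2=O)c1O | target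

**Step count**
Total: 3 steps. Longest linear sequence: 2 steps (1 → 4 → 10, or 5 → 7 → 10).

**Steps most likely to fail** (the route has only three steps, so all three are named)

Step 1, the proposed new twofold C–H hydroxylation, is the most uncertain. It may stop at the mono-phenol stage (2) or over-oxidise the electron-rich ring. The fallback uses known chemistry and changes the approach from C–H oxygenation to selective O-alkylation and side-chain homologation of a bought triol. It sets out from compound 5, which is already the starting material for ring B. Me2SO4 (1.0 equiv) and K2CO3 (1.0 equiv) in acetone at rt methylate the non-chelated, most acidic para hydroxyl to give 2,6-dihydroxy-4-methoxyacetophenone F1. BnBr (2.5 equiv) and K2CO3 in DMF at 80 °C protect both remaining phenols to give 2,6-bis(benzyloxy)-4-methoxyacetophenone F2. LiN(iPr)2 (LDA, 1.05 equiv) in THF at −78 °C, then MeI (1.1 equiv), methylates the ketone enolate once to give 2,6-bis(benzyloxy)-4-methoxypropiophenone F3. Hydrogenolysis (H2 1 atm, 10% Pd/C, EtOAc, rt) removes both benzyl groups, and the fallback comes back to the route at compound 4.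

Step 2 may give a mixture of mono-, 3,5-di- and tri-C-methylated products alongside 7. The fallback enforces geminal methylation by blocking and sets out from compound 5. Friedel–Crafts acetylation (Ac2O 1.1 equiv, MeSO3H cat., 80 °C) gives 2,4-diacetylphloroglucinol F4, which has a single free ring carbon. MeI (2.2 equiv) and NaOMe in MeOH then give 2,6-diacetyl-3,5-dihydroxy-4,4-dimethylcyclohexa-2,5-dien-1-one F5. Hot 80% aq. H2SO4 removes both acetyl groups to give filicinic acid F6. Mono C-acetylation of F6 (Ac2O 1 equiv, BF3·OEt2 as Lewis acid promoter) comes back to the route at compound 7.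

Step 3 may give mainly the two homodimers or the 2:1 trimer instead of the mixed dimer. The fallback fixes the CH2 donor on one partner and sets out from compound 4. A Mannich reaction (40% aq. Me2NH, 37% aq. CH2O, 1 equiv each, EtOH, rt) gives 3-[(dimethylamino)methyl]-2,6-dihydroxy-4-methoxypropiophenone F7. Heating F7 with 7 (1.1 equiv) in dioxane at 100 °C expels dimethylamine to give 3-hydroxy-5-methoxy-6-methylidene-2-propanoylcyclohexa-2,4-dien-1-one F8, an ortho-quinone methide that only the enol of 7 can capture. The fallback comes back to the route at compound 10.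

**Further compounds**
F1 | step 1 | 1-(2,6-dihydroxy-4-methoxyphenyl)ethan-1-one (2,6-dihydroxy-4-methoxyacetophenone) | CC(=O)c1c(O)cc(OC)cc1O
F2 | step 1 | 1-[2,6-bis(benzyloxy)-4-methoxyphenyl]ethan-1-one | CC(=O)c1c(OCc2ccccc2)cc(OC)cc1OCc1ccccc1
F3 | step 1 | 1-[2,6-bis(benzyloxy)-4-methoxyphenyl]propan-1-one | CCC(=O)c1c(OCc2ccccc2)cc(OC)cc1OCc1ccccc1
F4 | step 2 | 2,4-diacetylphloroglucinol | CC(=O)c1c(O)cc(O)c(C(C)=O)c1O
F5 | step 2 | 2,6-diacetyl-3,5-dihydroxy-4,4-dimethylcyclohexa-2,5-dien-1-one (diacetylfilicinic acid) | CC(=O)C1=C(O)C(C)(C)C(O)=C(C(C)=O)C1=O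
F6 | step 2 | 3,5-dihydroxy-4,4-dimethylcyclohexa-2,5-dien-1-one (filicinic acid) | CC1(C)C(O)=CC(=O)C=C1O
F7 | step 3 | 1-{3-[(dimethylamino)methyl]-2,6-dihydroxy-4-methoxyphenyl}propan-1-one | CCC(=O)c1c(O)cc(OC)c(CN(C)C)c1O
F8 | step 3 | 3-hydroxy-5-methoxy-6-methylidene-2-propanoylcyclohexa-2,4-dien-1-one (ortho-quinone methide) | CCC(=O)C1=C(O)C=C(OC)C(=C)C1=O
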